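**Plan**

1. Ring atoms are called O1, O2, C3 (the CH that carries CH2CO2Me), C4=C5 and C6 (the peroxyketal carbon with OMe and C16H33). The retrosynthesis loosens the C6–OMe bond (ketal exchange, both C6 epimers), takes the ester back to a CH2CH2OTBS group, then cuts the ring at O2–C3 and at C4=C5.
2. Enabling feature: the 3,6-dihydro-1,2-dioxine is a cyclic bis-allylic peroxide. Both oxygen-bearing ring carbons (C3 and C6) flank the only ring alkene, so each half can carry one vinyl group. Once O2–C3 is made, the O1–O2 bridge itself is the tether for ring-closing metathesis, and the six-membered ring forces the cis alkene.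
3. Forward: the C16 chain is joined to methoxyallene (C6 with its OMe in place), and perhydrolysis gives a vinyl hydroperoxy ketal. This is united in one flask with an (S)-allylic mesylate (O2–C3) and ring-closed (C4=C5). Desilylation, oxidation to the acid and methyl ester formation follow.
4. Stereochemistry: C3 (R) comes from a Sharpless-resolved (S)-allylic alcohol through SN2 inversion. C6 (S) is not biased by the route: it is settled last by acid-mediated ketal equilibration in MeOH and separation, the other epimer being recycled.

Key step: step 6

Remark: methoxyallene, 1-iodohexadecane, 3-[(tert-butyldimethylsilyl)oxy]propanal, vinylmagnesium bromide and D-(−)-diisopropyl tartrate are taken as purchasable.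
Remark: no thermodynamic preference between the two C6 ketal epimers is assumed; C3 is never exposed to base after it is set.

**Step 1**
Reactants: 1 methoxyallene; 2 1-iodohexadecane
Product: 3 3-methoxynonadeca-1,2-diene
Conditions: n-BuLi, THF, −40 °C; then 2, −40 °C to rt
Reagents that add atoms: none
Why: Deprotonation of methoxyallene at C1 and SN2 alkylation of the lithiated alkoxyallene by the primary iodide (α-alkylation of a lithiated alkoxyallene) should join the C16 chain to the future ketal carbon with its methoxy group already in place, without forming a stereocentre.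

**Step 2**
Reactants: 3 3-methoxynonadeca-1,2-diene
Product: 4 rac-3-hydroperoxy-3-methoxynonadec-1-ene
Conditions: anhydrous H2O2 in Et2O (3 equiv), PPTS (cat.), 0 °C
Reagents that add atoms: hydrogen peroxide, OO
Why: Acid-catalysed Markovnikov perhydrolysis of an enol ether should apply here, because the alkoxyallene is protonated at its central carbon (as in its acid-catalysed addition of alcohols and its hydrolysis to vinyl ketones) and the vinyl-substituted oxocarbenium ion is captured at carbon by H2O2; the new stereocentre forms racemic and is settled only in step 10.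

**Step 3**
Reactants: 5 3-[(tert-butyldimethylsilyl)oxy]propanal; 6 vinylmagnesium bromide
Product: 7 rac-5-[(tert-butyldimethylsilyl)oxy]pent-1-en-3-ol
Conditions: THF, −78 to 0 °C; aq. NH4Cl
Reagents that add atoms: none
Why: Grignard 1,2-addition of the vinyl nucleophile to the aldehyde should give the racemic secondary allylic alcohol that carries the future C3, the vinyl group for ring closure and the masked carboxyl carbon.

**Step 4**
Reactants: 7 rac-5-[(tert-butyldimethylsilyl)oxy]pent-1-en-3-ol
Product: 8 (S)-5-[(tert-butyldimethylsilyl)oxy]pent-1-en-3-ol
Conditions: Ti(OiPr)4 (cat.), D-(−)-diisopropyl tartrate (cat.), t-BuOOH (0.6 equiv), 4 Å molecular sieves, CH2Cl2, −20 °C; unreacted alcohol isolated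
Reagents that add atoms: none
Why: In this Sharpless kinetic resolution the D-(−)-tartrate catalyst should epoxidise the (R)-alcohol much faster, so the unreacted alcohol is recovered as the (S)-enantiomer, which fixes the absolute configuration that is later inverted to C3 (R).

**Step 5**
Reactants: 8 (S)-5-[(tert-butyldimethylsilyl)oxy]pent-1-en-3-ol
Product: 9 (S)-5-[(tert-butyldimethylsilyl)oxy]pent-1-en-3-yl methanesulfonate
Conditions: Ms2O, Et3N, CH2Cl2, −20 °C; used crude at once
Reagents that add atoms: methanesulfonic anhydride, CS(=O)(=O)OS(C)(=O)=O
Why: O-Sulfonylation with the anhydride (no chloride present that could open an SN2′ path) should give the allylic mesylate with retention, since the C–O bond is not touched.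

**Step 6**
Reactants: 4 rac-3-hydroperoxy-3-methoxynonadec-1-ene; 9 (S)-5-[(tert-butyldimethylsilyl)oxy]pent-1-en-3-yl methanesulfonate
Product: 11 tert-butyl{2-[(3R)-6-hexadecyl-6-methoxy-3,6-dihydro-1,2-dioxin-3-yl]ethoxy}dimethylsilane (both C6 epimers), via acyclic bis-allylic peroxide 10 (not isolated)
Conditions: KOtBu (1.0 equiv to 4), 18-crown-6, THF, −20 °C, then 9 (1.2 equiv), to 0 °C; after 4 is consumed, dilution with CH2Cl2, second-generation Hoveyda–Grubbs catalyst (5 mol %), 40 °C, same flask
Reagents that add atoms: none
Why: The potassium salt of hydroperoxide 4 should displace the mesylate of 9 by SN2 at the secondary allylic carbon, which makes the O2–C3 bond and turns the O1–O2 bridge into the tether that holds the two vinyl groups in reach; the ruthenium alkylidene should then load on the less hindered vinyl group next to C3 and close onto the vinyl group at the quaternary ketal carbon with loss of ethylene, which makes C4=C5. The closest known reaction types are the base-mediated alkylation of α-alkoxyalkyl hydroperoxides by secondary sulfonates and the ring-closing metathesis of bis-allylic ethers to 3,6-dihydro-2H-pyrans, dialkyl peroxides being tolerated by ruthenium alkylidenes. The six-membered ring is closed by ring-closing metathesis, and a six-membered ring can only hold the cis alkene, so no olefin geometry has to be controlled. C3 is set as R by inversion of the (S)-mesylate, whereas C6 is carried as both epimers from racemic 4 and is settled in step 10. The step needs SN2 over SN2′ and elimination, which the unhindered terminal oxygen of the weakly basic α-effect peroxide anion should favour, and it needs the free hydroperoxide to be gone before the carbene is added, which is secured by making 4 the limiting component.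

**Step 7**
Reactants: 11 tert-butyl{2-[(3R)-6-hexadecyl-6-methoxy-3,6-dihydro-1,2-dioxin-3-yl]ethoxy}dimethylsilane
Product: 12 2-[(3R)-6-hexadecyl-6-methoxy-3,6-dihydro-1,2-dioxin-3-yl]ethanol (both C6 epimers)
Conditions: CSA (cat.), MeOH, 0 °C to rt
Reagents that add atoms: none
Why: Acid-catalysed methanolysis of the primary silyl ether should free the alcohol, while methanol as solvent keeps C6 a methyl ketal whatever exchange occurs there and C3 is not involved.

**Step 8**
Reactants: 12 2-[(3R)-6-hexadecyl-6-methoxy-3,6-dihydro-1,2-dioxin-3-yl]ethanol
Product: 13 2-[(3R)-6-hexadecyl-6-methoxy-3,6-dihydro-1,2-dioxin-3-yl]acetic acid (both C6 epimers)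
Conditions: TEMPO (cat.), PhI(OAc)2, MeCN/pH 7 phosphate buffer, 0 °C to rt
Reagents that add atoms: water, O
Why: Oxoammonium (TEMPO/PhI(OAc)2) oxidation of the primary alcohol through the aldehyde hydrate should give the acid, since alkene and dialkyl peroxide are inert to it and the buffered, base-free medium avoids β-elimination of the peroxide from the intermediate aldehyde, so C3 is kept.

**Step 9**
Reactants: 13 2-[(3R)-6-hexadecyl-6-methoxy-3,6-dihydro-1,2-dioxin-3-yl]acetic acid
Product: 14 methyl 2-[(3R)-6-hexadecyl-6-methoxy-3,6-dihydro-1,2-dioxin-3-yl]acetate (both C6 epimers)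
Conditions: Me3SiCHN2, toluene/MeOH, 0 °C
Reagents that add atoms: trimethylsilyldiazomethane, C[Si](C)(C)C=[N+]=[N-]
Why: O-Methylation of the carboxylic acid by the diazoalkane (esterification under neutral conditions) should give the methyl ester without any base that could open the β-peroxy ester by retro-oxa-Michael reaction.

**Step 10**
Reactants: 14 methyl 2-[(3R)-6-hexadecyl-6-methoxy-3,6-dihydro-1,2-dioxin-3-yl]acetate (both C6 epimers)
Product: 15 chondrillin, methyl 2-[(3R,6S)-6-hexadecyl-6-methoxy-3,6-dihydro-1,2-dioxin-3-yl]acetate
Conditions: PPTS (cat.), MeOH, rt; chromatography on silica; recovered C6 epimer resubmitted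
Reagents that add atoms: methanol, CO
Why: Acid-catalysed ketal exchange should ionise the C6–OMe bond to the allylic peroxycarbenium ion, which methanol recaptures on either face, so any hemiketal formed earlier is re-ketalised and both epimers are funnelled into one equilibrium mixture from which the (6S)-epimer 15 is separated and the (6R)-epimer recycled, C3 not being touched.

**Compound list**

1 | methoxyallene (1-methoxypropa-1,2-diene) | COC=C=C | starting material
2 | 1-iodohexadecane | CCCCCCCCCCCCCCCCI | starting material
3 | 3-methoxynonadeca-1,2-diene | C=C=C(OC)CCCCCCCCCCCCCCCC | intermediate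
4 | rac-3-hydroperoxy-3-methoxynonadec-1-ene | C=CC(OC)(OO)CCCCCCCCCCCCCCCC | intermediate
5 | 3-[(tert-butyldimethylsilyl)oxy]propanal | O=CCCO[Si](C)(C)C(C)(C)C | starting material
6 | vinylmagnesium bromide | C=C[Mg]Br | starting material
7 | rac-5-[(tert-butyldimethylsilyl)oxy]pent-1-en-3-ol | C=CC(O)CCO[Si](C)(C)C(C)(C)C | intermediate
8 | (S)-5-[(tert-butyldimethylsilyl)oxy]pent-1-en-3-ol | C=C[C@@H](O)CCO[Si](C)(C)C(C)(C)C | intermediate
9 | (S)-5-[(tert-butyldimethylsilyl)oxy]pent-1-en-3-yl methanesulfonate | C=C[C@@H](OS(C)(=O)=O)CCO[Si](C)(C)C(C)(C)C | intermediate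
10 | tert-butyl({(3R)-3-[(3-methoxynonadec-1-en-3-yl)peroxy]pent-4-en-1-yl}oxy)dimethylsilane (both ketal epimers) | C=C[C@@H](CCO[Si](C)(C)C(C)(C)C)OOC(OC)(C=C)CCCCCCCCCCCCCCCC | intermediate
11 | tert-butyl{2-[(3R)-6-hexadecyl-6-methoxy-3,6-dihydro-1,2-dioxin-3-yl]ethoxy}dimethylsilane (both C6 epimers) | CCCCCCCCCCCCCCCCC1(OC)C=C[C@@H](CCO[Si](C)(C)C(C)(C)C)OO1 | intermediate
12 | 2-[(3R)-6-hexadecyl-6-methoxy-3,6-dihydro-1,2-dioxin-3-yl]ethanol (both C6 epimers) | CCCCCCCCCCCCCCCCC1(OC)C=C[C@@H](CCO)OO1 | intermediate
13 | 2-[(3R)-6-hexadecyl-6-methoxy-3,6-dihydro-1,2-dioxin-3-yl]acetic acid (both C6 epimers) | CCCCCCCCCCCCCCCCC1(OC)C=C[C@@H](CC(=O)O)OO1 | intermediate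
14 | methyl 2-[(3R)-6-hexadecyl-6-methoxy-3,6-dihydro-1,2-dioxin-3-yl]acetate (both C6 epimers) | CCCCCCCCCCCCCCCCC1(OC)C=C[C@@H](CC(=O)OC)OO1 | intermediate
15 | chondrillin, methyl 2-[(3R,6S)-6-hexadecyl-6-methoxy-3,6-dihydro-1,2-dioxin-3-yl]acetate | CCCCCCCCCCCCCCCC[C@@]1(OC)C=C[C@@H](CC(=O)OC)OO1 | target

**Step count and risks**

Total steps: 10. Longest linear sequence: 8 steps (from 5 through steps 3 to 10).

Most likely to fail, first: step 6. The ketal peroxide salt may attack the allylic mesylate at the terminus (SN2′) or cause elimination, the salt may decay under base, and hydroperoxide that has not been consumed may deactivate the ruthenium carbene. The fallback sets out from 9 and 3 and comes back to the route at 10. Mesylate 9 is displaced with inversion by H2O2/KOH in MeOH at 0 °C to give the secondary hydroperoxide tert-butyl{[(3R)-3-hydroperoxypent-4-en-1-yl]oxy}dimethylsilane F1. F1 is then added to allene 3 with catalytic PPTS in CH2Cl2 (the perhydrolysis of step 2 with an alkyl hydroperoxide), so the two halves are joined at the ketal C6–O1 bond under acid and not at O2–C3 under base. This gives 10 as an isolated, purified compound, which is closed to 11 with the second-generation Hoveyda–Grubbs catalyst in CH2Cl2 as a separate operation.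

Second: step 2. The perhydrolysis may run on to the geminal bis-hydroperoxide, adventitious water may capture the cation (vinyl ketone), or H2O2 may attack at the allene terminus. The fallback sets out from 3 and comes back at 4. Allene 3 is first taken with MeOH and catalytic PPTS to the isolable ketal 3,3-dimethoxynonadec-1-ene F2 (alcohol addition to an alkoxyallene). The peroxide is then brought in by trans-ketalisation of F2 with one equivalent of ethereal H2O2 and catalytic acid, which can be followed and stopped at the mono-exchange stage.

Third: step 5. The secondary allylic mesylate may ionise or undergo allylic transposition before or during use, with loss of configurational purity at the future C3. The fallback sets out from 4 and comes back at 13; it avoids the sulfonate and sets C3 by catalyst control. Iminium-catalysed enantioselective β-peroxidation of (E)-penta-2,4-dienal by 4, with (R)-α,α-diphenylprolinol trimethylsilyl ether and a carboxylic acid co-catalyst, should give (3R)-3-[(3-methoxynonadec-1-en-3-yl)peroxy]pent-4-enal F3. The (R)-catalyst is expected to give the R centre by analogy with the sense of its enal epoxidations. Ring-closing metathesis with the second-generation Hoveyda–Grubbs catalyst gives 2-[(3R)-6-hexadecyl-6-methoxy-3,6-dihydro-1,2-dioxin-3-yl]acetaldehyde F4. Pinnick oxidation (NaClO2, NaH2PO4, 2-methylbut-2-ene, t-BuOH/H2O) gives acid 13.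

**Further compounds**

F1 | step 6 | tert-butyl{[(3R)-3-hydroperoxypent-4-en-1-yl]oxy}dimethylsilane | C=C[C@@H](CCO[Si](C)(C)C(C)(C)C)OO
F2 | step 2 | 3,3-dimethoxynonadec-1-ene | C=CC(OC)(OC)CCCCCCCCCCCCCCCC
F3 | step 5 | (3R)-3-[(3-methoxynonadec-1-en-3-yl)peroxy]pent-4-enal (both ketal epimers) | CCCCCCCCCCCCCCCCC(OC)(C=C)OO[C@@H](C=C)CC=O
F4 | step 5 | 2-[(3R)-6-hexadecyl-6-methoxy-3,6-dihydro-1,2-dioxin-3-yl]acetaldehyde (both C6 epimers) | CCCCCCCCCCCCCCCCC1(OC)C=C[C@@H](CC=O)OO1
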